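**Retrosynthetic overview**
- Last bond: the C11=C12 (E) alkene, by Julia–Kocienski olefination of a peroxylactone aldehyde with a styrenyl PT-sulfone, so the styrene never meets the radical/O2 step.
- 1,2-Dioxane (second ring): 6-exo oxa-Michael addition of a C6 tertiary hydroperoxide onto the butenolide (cis-fusion sets C3 from C4). The hydroperoxide comes from Co-catalysed Isayama–Mukaiyama hydroperoxysilylation of a C6 1,1-disubstituted alkene; C6 is not controlled and the epimers are separated.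
- Butenolide (first ring): Still–Gennari olefination and lactonisation of an α-hydroxy aldehyde.
- C5–C6 bond: Cu-catalysed opening of (S)-2-methylglycidyl TBS ether (source of C4) by a 2-alkenyl Grignard reagent.
- Alkenyl bromide from (R)-citronellal (source of C8): alkyne homologation, bromoboration, then ozonolysis of the prenyl end to a masked C11 aldehyde.

Assumption: (R)-citronellal and (R)-2-methylglycidol are bought in ≥97% ee; plakortolide numbering (C1 lactone C=O, C3/C4 ring fusion, C6 peroxy carbon carrying the chain, C8 side-chain methine) is used in the comments.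

**Route**

Step 1
Reactants: 1 (R)-citronellal [(3R)-3,7-dimethyloct-6-enal]
Product: 2 (4R)-4,8-dimethylnon-7-en-1-yne
Conditions: Ohira–Bestmann reagent (1.2 equiv), K2CO3 (2 equiv), MeOH, 0 °C → rt
Reagents that add atoms: dimethyl (1-diazo-2-oxopropyl)phosphonate, CC(=O)C(=[N+]=[N-])P(=O)(OC)OC
Why: Seyferth–Gilbert homologation (Ohira–Bestmann variant) turns the aldehyde into the terminal alkyne under mild base, and the methyl-bearing centre (later C8) is β to the carbonyl, so it cannot epimerise.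

Step 2
Reactants: 2 (4R)-4,8-dimethylnon-7-en-1-yne
Product: 4 (4R)-2-bromo-4,8-dimethylnona-1,7-diene, via alkenylborane 3 (not isolated)
Conditions: B-Br-9-BBN (1.2 equiv), CH2Cl2, 0 °C; then AcOH, 0 °C → rt
Reagents that add atoms: B-bromo-9-borabicyclo[3.3.1]nonane, BrB1C2CCCC1CCC2
Why: Syn bromoboration of the terminal alkyne is Markovnikov (Br internal) and leaves the trisubstituted alkene alone, and protodeboronation with acetic acid gives the 2-bromo-1-alkene.

Step 3
Reactants: 4 (4R)-2-bromo-4,8-dimethylnona-1,7-diene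
Product: 6 (4R)-2-bromo-7,7-dimethoxy-4-methylhept-1-ene, via aldehyde 5 (not isolated)
Conditions: O3, CH2Cl2/MeOH (4:1), Sudan III, −78 °C; Me2S, −78 °C → rt; then TsOH·H2O (10 mol %), rt
Reagents that add atoms: methanol, CO
Why: Chemoselective ozonolysis cleaves the electron-rich trisubstituted alkene much faster than the bromine-deactivated vinyl bromide (indicator end-point), and acid-catalysed acetalisation in methanol masks the new C11 aldehyde.

Step 4
Reactants: 7 (R)-2-methylglycidol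
Product: 8 tert-butyldimethyl{[(2S)-2-methyloxiran-2-yl]methoxy}silane
Conditions: TBSCl (1.1 equiv), imidazole (1.5 equiv), CH2Cl2, 0 °C
Reagents that add atoms: tert-butyldimethylsilyl chloride, CC(C)(C)[Si](C)(C)Cl
Why: Silyl ether formation without an alkoxide avoids Payne rearrangement, so the quaternary centre is untouched (the descriptor changes from R to S only because the CIP priorities change).

Step 5
Reactants: 6 (4R)-2-bromo-7,7-dimethoxy-4-methylhept-1-ene; 8 tert-butyldimethyl{[(2S)-2-methyloxiran-2-yl]methoxy}silane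
Product: 10 (2S,6R)-1-[(tert-butyldimethylsilyl)oxy]-9,9-dimethoxy-2,6-dimethyl-4-methylidenenonan-2-ol, via Grignard reagent 9 (not isolated)
Conditions: Mg (I2 cat.), THF, 45 °C; then CuI (10 mol %), 8, THF, −30 → 0 °C; aq. NH4Cl
Reagents that add atoms: none
Why: Copper-catalysed SN2 opening of the 2,2-disubstituted epoxide at its CH2 terminus by the alkenyl Grignard reagent forms the C5–C6 bond and carries the epoxide configuration into the C4 tertiary alcohol unchanged.

Step 6
Reactants: 10 (2S,6R)-1-[(tert-butyldimethylsilyl)oxy]-9,9-dimethoxy-2,6-dimethyl-4-methylidenenonan-2-ol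
Product: 11 (2S,6R)-9,9-dimethoxy-2,6-dimethyl-4-methylidenenonane-1,2-diol
Conditions: CSA (10 mol %), MeOH, 0 °C → rt; Et3N quench
Reagents that add atoms: none
Why: Acid-catalysed methanolysis removes the primary TBS ether, while the dimethyl acetal only exchanges with the solvent and the alkene is not protonated by this weak acid.

Step 7
Reactants: 11 (2S,6R)-9,9-dimethoxy-2,6-dimethyl-4-methylidenenonane-1,2-diol
Product: 12 (2S,6R)-2-hydroxy-9,9-dimethoxy-2,6-dimethyl-4-methylidenenonanal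
Conditions: IBX (1.5 equiv), DMSO, rt
Reagents that add atoms: none
Why: IBX oxidation takes the primary alcohol of a 1,2-diol to the α-hydroxy aldehyde without glycol cleavage, the tertiary alcohol is inert, and the aldehyde has no α-hydrogen to epimerise.

Step 8
Reactants: 12 (2S,6R)-2-hydroxy-9,9-dimethoxy-2,6-dimethyl-4-methylidenenonanal
Product: 14 (5S)-5-[(4R)-7,7-dimethoxy-4-methyl-2-methylideneheptyl]-5-methylfuran-2(5H)-one, via Z-hydroxy enoate 13 (not isolated)
Conditions: (CF3CH2O)2P(O)CH2CO2Me, KHMDS, 18-crown-6, THF, −78 °C → rt; then PPTS (cat.), CH2Cl2, rt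
Reagents that add atoms: methyl 2-[bis(2,2,2-trifluoroethoxy)phosphoryl]acetate, COC(=O)CP(=O)(OCC(F)(F)F)OCC(F)(F)F
Why: Still–Gennari (Z-selective Horner–Wadsworth–Emmons) olefination places the ester cis to the tertiary hydroxyl, which lactonises to the butenolide (first ring) with C4 unchanged.

Step 9
Reactants: 14 (5S)-5-[(4R)-7,7-dimethoxy-4-methyl-2-methylideneheptyl]-5-methylfuran-2(5H)-one
Product: 15 (5S)-5-[(2RS,4R)-7,7-dimethoxy-2,4-dimethyl-2-(triethylsilylperoxy)heptyl]-5-methylfuran-2(5H)-one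
Conditions: Co(thd)2 (10 mol %), Et3SiH (2 equiv), O2 (1 atm), ClCH2CH2Cl, rt
Reagents that add atoms: dioxygen, O=O; triethylsilane, CC[SiH](CC)CC
Why: Isayama–Mukaiyama hydroperoxysilylation (Co–H hydrogen-atom transfer, then O2 capture of the tertiary radical) is Markovnikov and prefers the electron-rich 1,1-disubstituted alkene over the butenolide; the acyclic radical gives C6 as a roughly 1:1 epimer mixture that is resolved in step 10.

Step 10
Reactants: 15 (5S)-5-[(2RS,4R)-7,7-dimethoxy-2,4-dimethyl-2-(triethylsilylperoxy)heptyl]-5-methylfuran-2(5H)-one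
Product: 17 (3R,4aS,7aS)-3-[(2R)-5,5-dimethoxy-2-methylpentyl]-3,4a-dimethyl-3,4,4a,7a-tetrahydrofuro[3,2-c][1,2]dioxin-6(7H)-one, via hydroperoxide 16 (not isolated)
Conditions: HCl (cat.), MeOH, 0 °C; then Et2NH (cat.), CF3CH2OH, rt; SiO2 separation of the C6 epimers
Reagents that add atoms: none
Why: After methanolysis of the silyl peroxide, amine-catalysed intramolecular oxa-Michael addition (6-exo) of the hydroperoxide to the butenolide can only give the cis-fused bicycle, so C4 (S) fixes C3 (S); the (6R) epimer (4-Me and 6-Me cis) is isolated by chromatography from its C6 epimer.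

Step 11
Reactants: 17 (3R,4aS,7aS)-3-[(2R)-5,5-dimethoxy-2-methylpentyl]-3,4a-dimethyl-3,4,4a,7a-tetrahydrofuro[3,2-c][1,2]dioxin-6(7H)-one
Product: 18 (4R)-5-[(3R,4aS,7aS)-3,4a-dimethyl-6-oxohexahydrofuro[3,2-c][1,2]dioxin-3-yl]-4-methylpentanal
Conditions: 1 M aq. HCl, THF, rt
Reagents that add atoms: water, O
Why: Acid-catalysed acetal hydrolysis frees the C11 aldehyde, and the dialkyl peroxide and the lactone are stable to dilute aqueous acid.

Step 12
Reactants: 19 pent-4-en-1-ol; 20 styrene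
Product: 21 (4E)-5-phenylpent-4-en-1-ol
Conditions: Grubbs II (2 mol %), styrene (3 equiv), CH2Cl2, 40 °C
Reagents that add atoms: none
Why: Olefin cross-metathesis of a terminal alkene with excess styrene is strongly E-selective and driven by loss of ethene.

Step 13
Reactants: 21 (4E)-5-phenylpent-4-en-1-ol
Product: 22 1-phenyl-5-{[(4E)-5-phenylpent-4-en-1-yl]sulfanyl}-1H-tetrazole
Conditions: PT-SH (1.2 equiv), PPh3, DIAD, THF, 0 °C → rt
Reagents that add atoms: 1-phenyl-1H-tetrazole-5-thiol, Sc1nnnn1-c1ccccc1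
Why: Mitsunobu reaction of the primary alcohol with the acidic tetrazole thiol gives the sulfide cleanly.

Step 14
Reactants: 22 1-phenyl-5-{[(4E)-5-phenylpent-4-en-1-yl]sulfanyl}-1H-tetrazole
Product: 23 1-phenyl-5-{[(4E)-5-phenylpent-4-en-1-yl]sulfonyl}-1H-tetrazole
Conditions: (NH4)6Mo7O24·4H2O (10 mol %), 30% H2O2, EtOH, 0 °C → rt
Reagents that add atoms: hydrogen peroxide, OO
Why: Molybdate-catalysed peroxide oxidation takes the sulfide to the sulfone without epoxidising the styrene.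

Step 15
Reactants: 18 (4R)-5-[(3R,4aS,7aS)-3,4a-dimethyl-6-oxohexahydrofuro[3,2-c][1,2]dioxin-3-yl]-4-methylpentanal; 23 1-phenyl-5-{[(4E)-5-phenylpent-4-en-1-yl]sulfonyl}-1H-tetrazole
Product: 25 (3R,4aS,7aS)-3,4a-dimethyl-3-[(2R,5E,9E)-2-methyl-10-phenyldeca-5,9-dien-1-yl]-3,4,4a,7a-tetrahydrofuro[3,2-c][1,2]dioxin-6(7H)-one, via sulfonyl carbanion 24 (not isolated)
Conditions: 23 (1.2 equiv), KHMDS (1.15 equiv), DME, −60 °C; then 18, −60 °C → rt
Reagents that add atoms: none
Why: Julia–Kocienski olefination of the unbranched aldehyde with the pre-formed PT-sulfonyl potassium carbanion in DME gives the E alkene (Smiles rearrangement, loss of SO2), and adding the aldehyde to pre-formed carbanion at low temperature spares the base-sensitive β-peroxy lactone and all four stereocentres.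

**Compound list**

1 | (R)-citronellal, (3R)-3,7-dimethyloct-6-enal | C[C@H](CCC=C(C)C)CC=O | starting material
2 | (4R)-4,8-dimethylnon-7-en-1-yne | C[C@H](CCC=C(C)C)CC#C | intermediate
3 | 9-[(1Z,4R)-2-bromo-4,8-dimethylnona-1,7-dien-1-yl]-9-borabicyclo[3.3.1]nonane | C[C@H](CCC=C(C)C)C/C(Br)=C/B1C2CCCC1CCC2 | intermediate (not isolated)
4 | (4R)-2-bromo-4,8-dimethylnona-1,7-diene | C[C@H](CCC=C(C)C)CC(Br)=C | intermediate
5 | (4R)-6-bromo-4-methylhept-6-enal | C[C@H](CCC=O)CC(Br)=C | intermediate (not isolated)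
6 | (4R)-2-bromo-7,7-dimethoxy-4-methylhept-1-ene | C[C@H](CCC(OC)OC)CC(Br)=C | intermediate
7 | (R)-2-methylglycidol, [(2R)-2-methyloxiran-2-yl]methanol | C[C@@]1(CO)CO1 | starting material
8 | tert-butyldimethyl{[(2S)-2-methyloxiran-2-yl]methoxy}silane | C[C@@]1(CO[Si](C)(C)C(C)(C)C)CO1 | intermediate
9 | [(4R)-7,7-dimethoxy-4-methylhept-1-en-2-yl]magnesium bromide | C[C@H](CCC(OC)OC)CC(=C)[Mg]Br | intermediate (not isolated)
10 | (2S,6R)-1-[(tert-butyldimethylsilyl)oxy]-9,9-dimethoxy-2,6-dimethyl-4-methylidenenonan-2-ol | C[C@H](CCC(OC)OC)CC(=C)C[C@](CO[Si](C)(C)C(C)(C)C)(C)O | intermediate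
11 | (2S,6R)-9,9-dimethoxy-2,6-dimethyl-4-methylidenenonane-1,2-diol | C[C@H](CCC(OC)OC)CC(=C)C[C@](CO)(C)O | intermediate
12 | (2S,6R)-2-hydroxy-9,9-dimethoxy-2,6-dimethyl-4-methylidenenonanal | C[C@H](CCC(OC)OC)CC(=C)C[C@](C=O)(C)O | intermediate
13 | methyl (2Z,4S,8R)-4-hydroxy-11,11-dimethoxy-4,8-dimethyl-6-methylideneundec-2-enoate | C[C@H](CCC(OC)OC)CC(=C)C[C@](/C=C\C(=O)OC)(C)O | intermediate (not isolated)
14 | (5S)-5-[(4R)-7,7-dimethoxy-4-methyl-2-methylideneheptyl]-5-methylfuran-2(5H)-one | C[C@H](CCC(OC)OC)CC(=C)C[C@]1(C)OC(=O)C=C1 | intermediate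
15 | (5S)-5-[(2RS,4R)-7,7-dimethoxy-2,4-dimethyl-2-(triethylsilylperoxy)heptyl]-5-methylfuran-2(5H)-one, about 1:1 epimers at the peroxy carbon (drawn without that centre) | C[C@H](CCC(OC)OC)CC(C)(OO[Si](CC)(CC)CC)C[C@]1(C)OC(=O)C=C1 | intermediate
16 | (5S)-5-[(2RS,4R)-2-hydroperoxy-7,7-dimethoxy-2,4-dimethylheptyl]-5-methylfuran-2(5H)-one, epimer mixture | C[C@H](CCC(OC)OC)CC(C)(OO)C[C@]1(C)OC(=O)C=C1 | intermediate (not isolated)
17 | (3R,4aS,7aS)-3-[(2R)-5,5-dimethoxy-2-methylpentyl]-3,4a-dimethyl-3,4,4a,7a-tetrahydrofuro[3,2-c][1,2]dioxin-6(7H)-one | C[C@H](CCC(OC)OC)C[C@]1(C)C[C@]2(C)OC(=O)C[C@@H]2OO1 | intermediate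
18 | (4R)-5-[(3R,4aS,7aS)-3,4a-dimethyl-6-oxohexahydrofuro[3,2-c][1,2]dioxin-3-yl]-4-methylpentanal | C[C@H](CCC=O)C[C@]1(C)C[C@]2(C)OC(=O)C[C@@H]2OO1 | intermediate
19 | pent-4-en-1-ol | OCCCC=C | starting material
20 | styrene | C=Cc1ccccc1 | starting material
21 | (4E)-5-phenylpent-4-en-1-ol | OCCC/C=C/c1ccccc1 | intermediate
22 | 1-phenyl-5-{[(4E)-5-phenylpent-4-en-1-yl]sulfanyl}-1H-tetrazole | S(CCC/C=C/c1ccccc1)c1nnnn1-c1ccccc1 | intermediate
23 | 1-phenyl-5-{[(4E)-5-phenylpent-4-en-1-yl]sulfonyl}-1H-tetrazole | O=S(=O)(CCC/C=C/c1ccccc1)c1nnnn1-c1ccccc1 | intermediate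
24 | potassium (4E)-5-phenyl-1-[(1-phenyl-1H-tetrazol-5-yl)sulfonyl]pent-4-en-1-ide | [K+].[CH-](CC/C=C/c1ccccc1)S(=O)(=O)c1nnnn1-c1ccccc1 | intermediate (not isolated)
25 | (3R,4aS,7aS)-3,4a-dimethyl-3-[(2R,5E,9E)-2-methyl-10-phenyldeca-5,9-dien-1-yl]-3,4,4a,7a-tetrahydrofuro[3,2-c][1,2]dioxin-6(7H)-one (CNP0365311.2) | C[C@H](CC/C=C/CC/C=C/c1ccccc1)C[C@]1(C)C[C@]2(C)OC(=O)C[C@@H]2OO1 | target

**Step count and risks**

Total step count: 15 (steps 4 and 12–14 are side branches).
Longest linear sequence: 11 steps (1, 2, 3, 5, 6, 7, 8, 9, 10, 11, 15) from (R)-citronellal.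

Three steps most likely to fail:

1. Step 5. Forming a Grignard reagent from a functionalised 2-bromoalkene and opening a neopentyl-type epoxide can give Wurtz coupling, bromohydrin from MgBr2, or slow conversion. The fallback sets out from 6 through its Grignard reagent 9 and returns at 11. Reagent 9 is quenched with paraformaldehyde to give the allylic alcohol (4R)-7,7-dimethoxy-4-methyl-2-methylideneheptan-1-ol F1. CBr4/PPh3 converts it into the allylic bromide (4R)-2-(bromomethyl)-7,7-dimethoxy-4-methylhept-1-ene F2. The lithium enolate (LDA, THF, −78 °C) of commercial (2R,5R)-2-tert-butyl-5-methyl-1,3-dioxolan-4-one (Seebach's D-lactic acid acetal, C[C@H]1O[C@@H](C(C)(C)C)OC1=O) is alkylated by F2 anti to the tert-butyl group, the electrophile taking the place of H (self-regeneration of stereocentres). This gives the dioxolanone (2R,5S)-2-tert-butyl-5-[(4R)-7,7-dimethoxy-4-methyl-2-methylideneheptyl]-5-methyl-1,3-dioxolan-4-one F3. LiAlH4 (THF, 0 °C) reduces F3 to diol 11, so steps 4–6 are bypassed and C4 comes from D-lactic acid.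

2. Step 9. The cobalt hydride may also attack the butenolide or reduce the silyl peroxide to the alcohol, and C6 is formed without control, so about half the material is the wrong epimer. The fallback sets out from 11 and returns at 15; it installs the peroxide before the butenolide exists. The same Co(thd)2/Et3SiH/O2 conditions applied to 11 give the silyl peroxide diol (2S,4RS,6R)-9,9-dimethoxy-2,4,6-trimethyl-4-(triethylsilylperoxy)nonane-1,2-diol F4. IBX in DMSO oxidises it to the aldehyde (2S,4RS,6R)-2-hydroxy-9,9-dimethoxy-2,4,6-trimethyl-4-(triethylsilylperoxy)nonanal F5. Still–Gennari olefination then gives the enoate methyl (2Z,4S,6RS,8R)-4-hydroxy-11,11-dimethoxy-4,6,8-trimethyl-6-(triethylsilylperoxy)undec-2-enoate F6 (not isolated), which lactonises to 15. This does not cure the lack of C6 control; the epimers are still separated in step 10.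

3. Step 15. The β-peroxy lactone can open by E1cB (retro-Michael) under the carbanion or KHMDS, and some Z isomer may form. The fallback sets out from 15 and returns at 25; it moves ring closure to the end so the olefination meets only a butenolide, which has no acidic α-CH next to a β-leaving group. 1 M HCl in THF removes both the acetal and the silyl group from 15 to give the hydroperoxy aldehyde (4R,6RS)-6-hydroperoxy-4,6-dimethyl-7-[(2S)-2-methyl-5-oxo-2,5-dihydrofuran-2-yl]heptanal F7. Et3SiCl/imidazole re-silylates the hydroperoxide to (4R,6RS)-4,6-dimethyl-7-[(2S)-2-methyl-5-oxo-2,5-dihydrofuran-2-yl]-6-(triethylsilylperoxy)heptanal F8. Julia–Kocienski olefination of F8 with carbanion 24 gives (5S)-5-[(2RS,4R,7E,11E)-2,4-dimethyl-12-phenyl-2-(triethylsilylperoxy)dodeca-7,11-dien-1-yl]-5-methylfuran-2(5H)-one F9. HCl/MeOH frees the hydroperoxide (5S)-5-[(2RS,4R,7E,11E)-2-hydroperoxy-2,4-dimethyl-12-phenyldodeca-7,11-dien-1-yl]-5-methylfuran-2(5H)-one F10 (not isolated), and Et2NH/CF3CH2OH closes the dioxane to 25, which is separated from its C6 epimer at the end.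

**Further compounds**

F1 | step 5 | (4R)-7,7-dimethoxy-4-methyl-2-methylideneheptan-1-ol | C[C@H](CCC(OC)OC)CC(=C)CO
F2 | step 5 | (4R)-2-(bromomethyl)-7,7-dimethoxy-4-methylhept-1-ene | C[C@H](CCC(OC)OC)CC(=C)CBr
F3 | step 5 | (2R,5S)-2-tert-butyl-5-[(4R)-7,7-dimethoxy-4-methyl-2-methylideneheptyl]-5-methyl-1,3-dioxolan-4-one | C[C@H](CCC(OC)OC)CC(=C)C[C@]1(C)O[C@@H](C(C)(C)C)OC1=O
F4 | step 9 | (2S,4RS,6R)-9,9-dimethoxy-2,4,6-trimethyl-4-(triethylsilylperoxy)nonane-1,2-diol | C[C@H](CCC(OC)OC)CC(C)(OO[Si](CC)(CC)CC)C[C@](CO)(C)O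
F5 | step 9 | (2S,4RS,6R)-2-hydroxy-9,9-dimethoxy-2,4,6-trimethyl-4-(triethylsilylperoxy)nonanal | C[C@H](CCC(OC)OC)CC(C)(OO[Si](CC)(CC)CC)C[C@](C=O)(C)O
F6 | step 9 | methyl (2Z,4S,6RS,8R)-4-hydroxy-11,11-dimethoxy-4,6,8-trimethyl-6-(triethylsilylperoxy)undec-2-enoate | C[C@H](CCC(OC)OC)CC(C)(OO[Si](CC)(CC)CC)C[C@](/C=C\C(=O)OC)(C)O
F7 | step 15 | (4R,6RS)-6-hydroperoxy-4,6-dimethyl-7-[(2S)-2-methyl-5-oxo-2,5-dihydrofuran-2-yl]heptanal | C[C@H](CCC=O)CC(C)(OO)C[C@]1(C)OC(=O)C=C1
F8 | step 15 | (4R,6RS)-4,6-dimethyl-7-[(2S)-2-methyl-5-oxo-2,5-dihydrofuran-2-yl]-6-(triethylsilylperoxy)heptanal | C[C@H](CCC=O)CC(C)(OO[Si](CC)(CC)CC)C[C@]1(C)OC(=O)C=C1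
F9 | step 15 | (5S)-5-[(2RS,4R,7E,11E)-2,4-dimethyl-12-phenyl-2-(triethylsilylperoxy)dodeca-7,11-dien-1-yl]-5-methylfuran-2(5H)-one | C[C@H](CC/C=C/CC/C=C/c1ccccc1)CC(C)(OO[Si](CC)(CC)CC)C[C@]1(C)OC(=O)C=C1
F10 | step 15 | (5S)-5-[(2RS,4R,7E,11E)-2-hydroperoxy-2,4-dimethyl-12-phenyldodeca-7,11-dien-1-yl]-5-methylfuran-2(5H)-one | C[C@H](CC/C=C/CC/C=C/c1ccccc1)CC(C)(OO)C[C@]1(C)OC(=O)C=C1
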